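The runs stem from a simulated flask with constants of no real substance, noise included.

In a one-step world, substrate and partner would couple under the catalyst until one of them ran short, and left-handed product would climb with time towards that end. Here are the two runs you have; the flask you are asked about is the noon run followed further.

| flask | left-handed substrate | right-handed substrate | partner | free catalyst | racemization catalyst | temperature | remark | time |
|---|---|---|---|---|---|---|---|---|
| noon | 0.10 M | 0.10 M | 0.25 M | 0.10 mM | 2.5 mM | 0 °C | the very flask that is asked about, followed so far |  |
| winter | 0.050 M | 0.050 M | 0.25 M | 0.10 mM | 2.5 mM | −15 °C | run made earlier |  |
| flask | 0.10 M | 0.10 M | 0.250 M | 0.10 mM | 2.5 mM | 0 °C |  | 4.0 min |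

- noon (time / min: left-handed product / %): 0.500: 29.8; 1.00: 29.8; 1.33: 30.0; 2.00: 30.1; 2.50: 29.8
- winter (time / min: left-handed product / %): 1.00: 51.8; 2.00: 51.9; 3.00: 51.4; 5.00: 52.5; 6.00: 51.9

(readings scatter by 0.3 percentage points)

* left-handed product, in percent of the left-handed substrate and right-handed substrate together first charged, at 4.0 min
* which option adds most left-handed product ("none" when 2 percentage points or less is all one gets) (theta / epsilon / alpha / delta / beta / none)
* left-handed product present, with what was taken out counted in, in percent of the left-handed substrate and right-handed substrate together first charged, after theta
* left-handed product present, with what was taken out counted in, in percent of the left-handed substrate and right-handed substrate together first charged, after epsilon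

- free catalyst is single-handed; left-handed substrate and right-handed substrate are mirror images of each other, charged as a racemate, each of them at the stated concentration
- left-handed product that was removed still counts
- the analysis behind the earlier runs scatters by 0.3 percentage points, standard deviation
- reactions considered so far: partner + free catalyst + right-handed substrate -> free catalyst + right-handed product; 2 racemization catalyst <-> resting dimer; partner -> decomposed reagent; partner + free catalyst + left-handed substrate -> free catalyst + left-handed product; left-handed substrate + racemization catalyst <-> right-handed substrate + racemization catalyst
- "the catalyst" is free catalyst with its forms; racemization catalyst is a second catalyst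
- additions bring no volume worth counting

- theta: at 4.0 min add partner, 50.0 % of the amount charged, then wait 8.0 min
- epsilon: at 4.0 min take out 90 % of the left-handed product then present, then wait 8.0 min
- alpha: at 4.0 min raise the temperature by 25 K, then wait 8.0 min
- delta: at 4.0 min add free catalyst, 100 % of the amount charged, then wait 8.0 min
- beta: change nothing and wait 8.0 min more

Read the noon column first. From 0.500 min to 2.50 min it stays flat within the scatter of 0.3 percentage points, at an average of 29.9 %. So the climb ended before the first reading, and that average is my figure for the flask at 4.0 min. The winter column is just as flat, at 51.9 %.

Now set column against column. Left-handed substrate is half of the pair charged, and the winter run stands above that, so right-handed substrate does get turned over into left-handed substrate. A stop near 29.9 % is therefore no lack of substrate.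

That points to partner: its charge of 0.250 M is more than the 0.200 M of the two substrates together, but it also decays on its own, so it can still be the first to run out, which would make it the limiting reagent in practice though not by charge. Coupling and decay are both first order in partner, so its level cancels from their ratio, and at fixed catalyst and temperature substrate level is what sets the split. I assume decay is the faster of the two. Each bit of partner then converts a fixed fraction of what is unconverted, a pseudo-first-order fall counted in partner dosed rather than in time.

The noon average gives 0.355. This is the reach of one partner charge: the natural logarithm of one over the fraction of the charge not turned into left-handed product. Right-handed product has no reading, so it is not counted. The winter run, colder with the same partner charge, reads 0.732, twice the noon reach.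

Theta brings the flask to 150 % charges, so I expect 41.3 %, a gain of 11 points against a margin of 2 points. The other options bring no partner to a flask that has stopped moving, so after epsilon I expect 29.9 % still.

The forecast gave 30 %, theta as best, 42 % after theta (range 33 % to 47 %) and 30 % after epsilon, on the ground “so the flask has truly stopped”.

The flask gives 29.6 % at 4.0 min, theta as best with 11 points added, 40.6 % after theta and 29.6 % after epsilon.

    partner + free catalyst + right-handed substrate → free catalyst + right-handed product (k = 9700 /M²/s, Ea = 11.0 kJ/mol)
    2 racemization catalyst ⇌ resting dimer, settled at all times (K = 50.0 /M, ΔH = 24.0 kJ/mol)
    partner → decomposed reagent (k = 0.410 /s, Ea = 61.0 kJ/mol)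
    partner + free catalyst + left-handed substrate → free catalyst + left-handed product (k = 22000 /M²/s, Ea = 13.0 kJ/mol)
    left-handed substrate + racemization catalyst ⇌ right-handed substrate + racemization catalyst, rate k5*[racemization catalyst]*[left-handed substrate] forward; the back reaction follows from the equilibrium constant (k = 55.0 /M/s, Ea = 44.0 kJ/mol)
    (constants at 0 °C)

Read back over 150 % charges, 40.6 % is a reach of 0.347 per charge, beside my 0.355. At 0.0187 min partner goes to decomposed reagent 2.8 times as fast as it couples into left-handed product, and by 0.400 min partner stands at 0 % of its charge while left-handed substrate still stands at 27.5 %. Take the neighbour charged with 0.15 M of partner, otherwise like this flask: 0.600 of a charge at the noon reach gives 19.2 %, and computed it holds 19.7 %.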